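Of the solid substrate, 0% is left in the blue run at 10.0 d and 0% in the green run at 10.0 d. From there to 12.0 d, side product A and target stay within the scatter of 1 percentage point in both runs.

in all of them: solid substrate 0.50 M

| flask | reagent | protic impurity | remark | time |
|---|---|---|---|---|
| blue | 2.5 equiv | 10 mM | run made earlier |  |
| green | 4 equiv | 10 mM | run made earlier |  |
| flask | 1.80 equiv | 10.0 mM |  | 15 d |

| run | time / d | side product A / % | target / % | solid substrate / % |
|---|---|---|---|---|
| blue | 2.08 | 58.5 | 4.7 | 0.2 |
| blue | 4.00 | 76.0 | 6.3 | 0 |
| blue | 6.00 | 75.5 | 10.5 | 0 |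
| blue | 8.00 | 76.2 | 9.6 | 0.1 |
| blue | 10.0 | 75.9 | 9.4 | 0 |
| blue | 12.0 | 76.7 | 9.5 | 0 |
| green | 0.833 | 18.1 | 0 | 43.3 |
| green | 2.50 | 66.9 | 7.8 | 0.5 |
| green | 4.00 | 74.0 | 9.2 | 0.2 |
| green | 6.00 | 75.4 | 13.6 | 0.7 |
| green | 10.0 | 76.5 | 11.1 | 0 |
| green | 12.0 | 77.5 | 11.6 | 0 |

(each reading ± 1 percentage point)

1. share of side product A in side product A plus target at 4.0 h
2. share of side product A in side product A plus target at 15 d

- given per volume of solution although it is solid: solid substrate
- at the start none of the solid substrate is in solution

So I read the late ratio of target to side product A, a selectivity factor, from the last two readings of each run. It is 0.124 in the blue run and 0.147 in the green run. Between these runs, the ratio grows as reagent to the power 0.370, the reagent order of the selectivity, a reading with their scatter in it.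

For the flask at 1.80 equiv, I reckon a ratio of 0.110, so side product A holds a share of 90.1% at 15 d. The green run shows target 0% at 0.833 d, and 4.0 h is earlier, so I expect an early share near 100%.

The forecast gives 97% and 91%, on “a weak reagent order of about 0.4”. Its late share stands above my 90.1%.

The flask gives 99.6% and 90.0%. At 15.0 d it holds target 8.58% against side product A 77.0%, a ratio of 0.111 beside my 0.110.

    starting material ⇌ intermediate (K = 1.80, k = 1.84 × 10⁻⁴ min⁻¹)
    reagent + intermediate → target (k = 2.27 × 10⁻⁴ M⁻¹ min⁻¹)
    starting material → side product A (k = 7.39 × 10⁻⁴ min⁻¹)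
    starting material + protic impurity → quenched substrate (k = 0.0448 M⁻¹ min⁻¹)
    solid substrate ⇌ starting material, rate k5*(cs5 - [starting material]) while solid is left; crystals form when [starting material] > cs5 (solubility = 0.370 M, k = 8.97 × 10⁻⁴ min⁻¹)
    starting material + intermediate → side product B (k = 0.00251 M⁻¹ min⁻¹)

In this scheme, target forms from reagent and intermediate, while side product A forms from starting material without reagent. I try the order 0.370 on the neighbouring flask with 0.450 equiv of reagent, its other charges as in the recipe. It gives a ratio of 0.0656, so a share of side product A of 93.8%. That flask gives 95.4%, with target 3.77% against side product A 78.9% at 15.0 d, a ratio of 0.0477, lower than my 0.0656. So the order 0.370 does not hold down to that charge: from the flask at 1.80 equiv to this neighbouring flask, the ratio falls with an order of 0.612.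

The readings stem from a simulated flask for an exercise; scatter was added.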